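**Retrosynthetic overview**

1. The angelate is put on the 3β-OH last (Yamaguchi). Before that, C10 is set by hydrogenolysis of a blocking C9–Br together with cis-hydrogenation of C9=C10, and the C3 alcohol is inverted by oxidation and hydride reduction.
2. Key disconnection C4–C5 (closure of ring A): intramolecular para-C-alkylation of a phenolate by a (2R,3R)-trans-epoxide, i.e. an alkylative dearomatization. The enabling feature is that ring B (C5–C10) carries its C8 carbonyl 1,4 to the methyl-bearing quaternary C5, so ring B is a dearomatized p-cresol whose para carbon C5 is nucleophilic, and C4 is vicinal to the oxygenated C3, so C3/C4 are the two carbons of an epoxide.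
3. Ring order: ring B is present from the start as the benzene ring of 3-bromo-4-methylphenol. Ring A is formed in the key step, which also creates C3, C4 and C5 as stereocentres and unveils the C8 ketone.
4. The flat arene is dressed first: B-alkyl Suzuki coupling (tether C1–C4/C15), ortho-iodination, Stille coupling and asymmetric hydrogenation (C11 side chain), ortho-bromination (blocks C9), Shi epoxidation (C3/C4).

Key step: step 10

Remark: eremophilane numbering is used for the carbons (C1–C10 decalin, C11–C13 propanoate, C14 on C5, C15 on C4); the aryl pivalate of step 4 is assumed to be needed because a free phenolate would not survive Oxone in step 7.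

**Route**

Step 1
Reactants: 1 3-bromo-4-methylphenol; 2 (E)-penta-1,3-diene
Product: 4 4-methyl-3-[(E)-pent-3-en-1-yl]phenol, via B-[(E)-pent-3-en-1-yl]-9-BBN 3 (not isolated)
Conditions: 2 (excess), 9-BBN, THF, 0 °C to rt; then 1, Pd(dppf)Cl2 (5 mol%), aq. K3PO4, DMF, 60 °C
Reagents that add atoms: none
Why: 9-BBN should hydroborate the diene at its terminal CH2 and the homoallyl borane should undergo B-alkyl Suzuki–Miyaura coupling with the aryl bromide (free phenols are tolerated), which installs the future C1–C4 and C15 with the E geometry of the diene; no stereocentre is formed.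

Step 2
Reactants: 4 4-methyl-3-[(E)-pent-3-en-1-yl]phenol
Product: 5 2-iodo-4-methyl-5-[(E)-pent-3-en-1-yl]phenol
Conditions: NIS (1.05 equiv), MeCN, 0 °C
Reagents that add atoms: N-iodosuccinimide, O=C1CCC(=O)N1I
Why: Electrophilic aromatic iodination of the phenol should go to the less hindered ortho carbon (future C7), since the para position carries the methyl group and the other ortho carbon is flanked by the tether, while the isolated alkene reacts much more slowly than the phenol.

Step 3
Reactants: 5 2-iodo-4-methyl-5-[(E)-pent-3-en-1-yl]phenol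
Product: 6 2-bromo-6-iodo-4-methyl-3-[(E)-pent-3-en-1-yl]phenol
Conditions: NBS (1.05 equiv), i-Pr2NH (10 mol%), CH2Cl2, −20 °C
Reagents that add atoms: N-bromosuccinimide, O=C1CCC(=O)N1Br
Why: Amine-catalysed ortho-bromination of the phenol should take the only remaining activated position (future C9) and installs the temporary blocking group that later forces para-alkylation.

Step 4
Reactants: 6 2-bromo-6-iodo-4-methyl-3-[(E)-pent-3-en-1-yl]phenol
Product: 7 2-bromo-6-iodo-4-methyl-3-[(E)-pent-3-en-1-yl]phenyl 2,2-dimethylpropanoate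
Conditions: PivCl, Et3N, DMAP (cat.), CH2Cl2, rt
Reagents that add atoms: pivaloyl chloride, CC(C)(C)C(Cl)=O
Why: O-Acylation gives an aryl pivalate that should survive the pH 10.5 medium of the Shi epoxidation and shield the electron-rich ring from Oxone, yet is cleaved by hydroxide in step 8.

Step 5
Reactants: 8 methyl propiolate
Product: 9 methyl 2-(tributylstannyl)prop-2-enoate
Conditions: Bu3SnH, Pd(PPh3)4 (2 mol%), THF, 0 °C to rt
Reagents that add atoms: tributyltin hydride, CCCC[SnH](CCCC)CCCC
Why: Palladium-catalysed syn-hydrostannation of an alkynoate places tin on the alpha carbon and should give the alpha-stannyl acrylate as the main regioisomer.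

Step 6
Reactants: 7 2-bromo-6-iodo-4-methyl-3-[(E)-pent-3-en-1-yl]phenyl 2,2-dimethylpropanoate; 9 methyl 2-(tributylstannyl)prop-2-enoate
Product: 10 methyl 2-{3-bromo-5-methyl-4-[(E)-pent-3-en-1-yl]-2-(pivaloyloxy)phenyl}prop-2-enoate
Conditions: Pd(PPh3)4 (5 mol%), CuI (10 mol%), DMF, 50 °C
Reagents that add atoms: none
Why: Stille coupling should occur only at the C–I bond, because the C–Br bond is both less reactive and flanked by two ortho substituents, and it attaches C11–C13 as a 2-arylacrylate.

Step 7
Reactants: 10 methyl 2-{3-bromo-5-methyl-4-[(E)-pent-3-en-1-yl]-2-(pivaloyloxy)phenyl}prop-2-enoate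
Product: 11 methyl 2-{3-bromo-5-methyl-4-[2-((2R,3R)-3-methyloxiran-2-yl)ethyl]-2-(pivaloyloxy)phenyl}prop-2-enoate
Conditions: D-fructose-derived Shi ketone (30 mol%), Oxone, K2CO3, Bu4NHSO4 (cat.), MeCN–dimethoxymethane–aq. buffer (pH 10.5), 0 °C
Reagents that add atoms: Oxone (potassium peroxymonosulfate), [K+].[O-]S(=O)(=O)OO
Why: Shi epoxidation through the spiro transition state of the chiral dioxirane should convert the electron-rich trans-alkene (not the electron-poor acrylate) into the (R,R)-epoxide, which fixes C3 and C4 by reagent control.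

Step 8
Reactants: 11 methyl 2-{3-bromo-5-methyl-4-[2-((2R,3R)-3-methyloxiran-2-yl)ethyl]-2-(pivaloyloxy)phenyl}prop-2-enoate
Product: 12 2-{3-bromo-2-hydroxy-5-methyl-4-[2-((2R,3R)-3-methyloxiran-2-yl)ethyl]phenyl}prop-2-enoic acid
Conditions: LiOH, THF–MeOH–H2O, rt; then cold dil. HCl to pH 4
Reagents that add atoms: lithium hydroxide, [Li+].[OH-]
Why: Saponification should cleave the methyl ester and the aryl pivalate while the dialkyl epoxide is inert to hydroxide at room temperature, giving the free acid needed for the next two steps.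

Step 9
Reactants: 12 2-{3-bromo-2-hydroxy-5-methyl-4-[2-((2R,3R)-3-methyloxiran-2-yl)ethyl]phenyl}prop-2-enoic acid
Product: 13 (2R)-2-{3-bromo-2-hydroxy-5-methyl-4-[2-((2R,3R)-3-methyloxiran-2-yl)ethyl]phenyl}propanoic acid
Conditions: Ru(OAc)2[(R)-BINAP] (1 mol%), H2 (50 bar), MeOH, rt
Reagents that add atoms: none
Why: Carboxylate-directed Ru–BINAP asymmetric hydrogenation of the 2-arylacrylic acid should set C11 as R by catalyst control ((R)-BINAP is the antipode of the ligand that leads to (S)-2-arylpropanoic acids) and leaves aryl bromide and epoxide untouched.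

Step 10
Reactants: 13 (2R)-2-{3-bromo-2-hydroxy-5-methyl-4-[2-((2R,3R)-3-methyloxiran-2-yl)ethyl]phenyl}propanoic acid
Product: 14 (2R)-2-[(7R,8R,8aR)-4-bromo-7-hydroxy-8,8a-dimethyl-3-oxo-3,5,6,7,8,8a-hexahydronaphthalen-2-yl]propanoic acid
Conditions: t-BuOK (2.2 equiv), t-BuOH–THF, 0.01 M, 75 °C; then cold dil. HCl
Reagents that add atoms: none
Why: Deprotonation gives the phenolate (the carboxylate keeps C11 non-acidic and cannot lactonize), whose para carbon C5, the methyl-bearing ring carbon, opens the epoxide at the distal carbon C4 in an SN2 reaction with inversion, so that ring A closes and ring B emerges as the 2,5-cyclohexadienone; this is a Winstein–Masamune alkylative dearomatization by Ar2-6 phenolate participation with an epoxide as the electrophile. Ring A closes in a six-membered mode with the phenolate C=C inside the new ring (6-enolendo) and both epoxide carbons in the ring, whereas attack at C3 would be a disfavoured 5-enolendo closure. C3 keeps the epoxide configuration and C4 is inverted, so the (2R,3R)-epoxide fixes both; the anti-periplanar opening forces O-3 equatorial in a chair transition state in which the C4 methyl is equatorial and the incipient angular methyl axial, so the two methyl groups end up cis and the quaternary C5 is formed from one arene face only. The step needs para- over ortho-C-alkylation and C- over O-alkylation: the bromine on C9 blocks the only other ring carbon within reach (a halogen-bearing carbon is a poor ipso position), O-alkylation is impossible within the molecule for a meta tether and is held back between molecules by high dilution and the two ortho substituents. The product is the 3α-alcohol, which is corrected in steps 12 and 13.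

Step 11
Reactants: 14 (2R)-2-[(7R,8R,8aR)-4-bromo-7-hydroxy-8,8a-dimethyl-3-oxo-3,5,6,7,8,8a-hexahydronaphthalen-2-yl]propanoic acid
Product: 15 methyl (2R)-2-[(7R,8R,8aR)-4-bromo-7-hydroxy-8,8a-dimethyl-3-oxo-3,5,6,7,8,8a-hexahydronaphthalen-2-yl]propanoate
Conditions: MeI, KHCO3, DMF, rt
Reagents that add atoms: iodomethane, CI
Why: O-Alkylation of the carboxylate under weakly basic conditions should give the methyl ester without touching the secondary alcohol or epimerizing C11.

Step 12
Reactants: 15 methyl (2R)-2-[(7R,8R,8aR)-4-bromo-7-hydroxy-8,8a-dimethyl-3-oxo-3,5,6,7,8,8a-hexahydronaphthalen-2-yl]propanoate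
Product: 16 methyl (2R)-2-[(8R,8aR)-4-bromo-8,8a-dimethyl-3,7-dioxo-3,5,6,7,8,8a-hexahydronaphthalen-2-yl]propanoate
Conditions: Dess–Martin periodinane, pyridine, CH2Cl2, 0 °C to rt
Reagents that add atoms: none
Why: Dess–Martin oxidation removes the temporary 3α configuration, and the pyridine buffer should prevent enolization and epimerization at C4.

Step 13
Reactants: 16 methyl (2R)-2-[(8R,8aR)-4-bromo-8,8a-dimethyl-3,7-dioxo-3,5,6,7,8,8a-hexahydronaphthalen-2-yl]propanoate
Product: 17 methyl (2R)-2-[(7S,8R,8aR)-4-bromo-7-hydroxy-8,8a-dimethyl-3-oxo-3,5,6,7,8,8a-hexahydronaphthalen-2-yl]propanoate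
Conditions: L-Selectride (1.05 equiv), THF, −78 °C; then H2O
Reagents that add atoms: none
Why: The bulky hydride should attack the saturated C3 ketone from the equatorial side, away from the syn-axial angular methyl on C5, and give the axial 3β-alcohol cis to the C4 methyl, while the hindered cross-conjugated bromodienone and the ester are expected to be left alone at −78 °C.

Step 14
Reactants: 17 methyl (2R)-2-[(7S,8R,8aR)-4-bromo-7-hydroxy-8,8a-dimethyl-3-oxo-3,5,6,7,8,8a-hexahydronaphthalen-2-yl]propanoate
Product: 18 methyl (2R)-2-[(4aR,7S,8R,8aR)-7-hydroxy-8,8a-dimethyl-3-oxo-3,4,4a,5,6,7,8,8a-octahydronaphthalen-2-yl]propanoate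
Conditions: H2 (1 atm), 5% Pd/C, Et3N, EtOAc, 0 °C to rt, stopped after 2 equiv H2
Reagents that add atoms: none
Why: Hydrogenolysis of the vinylic C–Br bond anchors the C9=C10 arm on palladium, and syn-delivery of hydrogen to C10 from the face of the angular methyl (the usual course for 4a-methyl octalones, whose other face is blocked by the axial hydrogens of ring A) should set the cis ring fusion, while the C6=C7 bond, alpha-branched and next to the quaternary centre, should be the slower alkene.

Step 15
Reactants: 18 methyl (2R)-2-[(4aR,7S,8R,8aR)-7-hydroxy-8,8a-dimethyl-3-oxo-3,4,4a,5,6,7,8,8a-octahydronaphthalen-2-yl]propanoate; 19 angelic acid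
Product: 21 methyl (2R)-2-[(4aR,7S,8R,8aR)-8,8a-dimethyl-7-{[(2Z)-2-methylbut-2-enoyl]oxy}-3-oxo-3,4,4a,5,6,7,8,8a-octahydronaphthalen-2-yl]propanoate, via angeloyl 2,4,6-trichlorobenzoyl anhydride 20 (not isolated)
Conditions: 19, 2,4,6-trichlorobenzoyl chloride, Et3N, toluene, rt; then 18, DMAP, toluene, 60 °C
Reagents that add atoms: none
Why: Yamaguchi esterification through the mixed anhydride acylates the hindered secondary alcohol on oxygen under conditions known to keep the Z geometry of angelates, and no stereocentre is touched.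

**Compound list**

1 | 3-bromo-4-methylphenol | Cc1ccc(O)cc1Br | starting material
2 | (E)-penta-1,3-diene | C=C/C=C/C | starting material
3 | B-[(E)-pent-3-en-1-yl]-9-borabicyclo[3.3.1]nonane | C/C=C/CCB1C2CCCC1CCC2 | intermediate
4 | 4-methyl-3-[(E)-pent-3-en-1-yl]phenol | C/C=C/CCc1cc(O)ccc1C | intermediate
5 | 2-iodo-4-methyl-5-[(E)-pent-3-en-1-yl]phenol | C/C=C/CCc1cc(O)c(I)cc1C | intermediate
6 | 2-bromo-6-iodo-4-methyl-3-[(E)-pent-3-en-1-yl]phenol | C/C=C/CCc1c(Br)c(O)c(I)cc1C | intermediate
7 | 2-bromo-6-iodo-4-methyl-3-[(E)-pent-3-en-1-yl]phenyl 2,2-dimethylpropanoate | C/C=C/CCc1c(Br)c(OC(=O)C(C)(C)C)c(I)cc1C | intermediate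
8 | methyl propiolate | C#CC(=O)OC | starting material
9 | methyl 2-(tributylstannyl)prop-2-enoate | C=C(C(=O)OC)[Sn](CCCC)(CCCC)CCCC | intermediate
10 | methyl 2-{3-bromo-5-methyl-4-[(E)-pent-3-en-1-yl]-2-(pivaloyloxy)phenyl}prop-2-enoate | C/C=C/CCc1c(Br)c(OC(=O)C(C)(C)C)c(C(=C)C(=O)OC)cc1C | intermediate
11 | methyl 2-{3-bromo-5-methyl-4-[2-((2R,3R)-3-methyloxiran-2-yl)ethyl]-2-(pivaloyloxy)phenyl}prop-2-enoate | COC(=O)C(=C)c1cc(C)c(CC[C@H]2O[C@@H]2C)c(Br)c1OC(=O)C(C)(C)C | intermediate
12 | 2-{3-bromo-2-hydroxy-5-methyl-4-[2-((2R,3R)-3-methyloxiran-2-yl)ethyl]phenyl}prop-2-enoic acid | OC(=O)C(=C)c1cc(C)c(CC[C@H]2O[C@@H]2C)c(Br)c1O | intermediate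
13 | (2R)-2-{3-bromo-2-hydroxy-5-methyl-4-[2-((2R,3R)-3-methyloxiran-2-yl)ethyl]phenyl}propanoic acid | C[C@@H](C(=O)O)c1cc(C)c(CC[C@H]2O[C@@H]2C)c(Br)c1O | intermediate
14 | (2R)-2-[(7R,8R,8aR)-4-bromo-7-hydroxy-8,8a-dimethyl-3-oxo-3,5,6,7,8,8a-hexahydronaphthalen-2-yl]propanoic acid (3α-OH, 4β-Me, 5β-Me) | O[C@@H]1CCC2=C(Br)C(=O)C([C@@H](C)C(=O)O)=C[C@]2(C)[C@H]1C | intermediate
15 | methyl (2R)-2-[(7R,8R,8aR)-4-bromo-7-hydroxy-8,8a-dimethyl-3-oxo-3,5,6,7,8,8a-hexahydronaphthalen-2-yl]propanoate | O[C@@H]1CCC2=C(Br)C(=O)C([C@@H](C)C(=O)OC)=C[C@]2(C)[C@H]1C | intermediate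
16 | methyl (2R)-2-[(8R,8aR)-4-bromo-8,8a-dimethyl-3,7-dioxo-3,5,6,7,8,8a-hexahydronaphthalen-2-yl]propanoate | O=C1CCC2=C(Br)C(=O)C([C@@H](C)C(=O)OC)=C[C@]2(C)[C@H]1C | intermediate
17 | methyl (2R)-2-[(7S,8R,8aR)-4-bromo-7-hydroxy-8,8a-dimethyl-3-oxo-3,5,6,7,8,8a-hexahydronaphthalen-2-yl]propanoate (3β-OH) | O[C@H]1CCC2=C(Br)C(=O)C([C@@H](C)C(=O)OC)=C[C@]2(C)[C@H]1C | intermediate
18 | methyl (2R)-2-[(4aR,7S,8R,8aR)-7-hydroxy-8,8a-dimethyl-3-oxo-3,4,4a,5,6,7,8,8a-octahydronaphthalen-2-yl]propanoate | O[C@H]1CC[C@@H]2CC(=O)C([C@@H](C)C(=O)OC)=C[C@]2(C)[C@H]1C | intermediate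
19 | angelic acid, (2Z)-2-methylbut-2-enoic acid | C/C=C(/C)C(=O)O | starting material
20 | angeloyl 2,4,6-trichlorobenzoyl anhydride | C/C=C(/C)C(=O)OC(=O)c1c(Cl)cc(Cl)cc1Cl | intermediate
21 | methyl (2R)-2-[(4aR,7S,8R,8aR)-8,8a-dimethyl-7-{[(2Z)-2-methylbut-2-enoyl]oxy}-3-oxo-3,4,4a,5,6,7,8,8a-octahydronaphthalen-2-yl]propanoate | C/C=C(/C)C(=O)O[C@H]1CC[C@@H]2CC(=O)C([C@@H](C)C(=O)OC)=C[C@]2(C)[C@H]1C | target

**Step count and risks**

Total steps: 15 (14 on the main line plus the preparation of stannane 9).
Longest linear sequence: 14 steps (1 to 21 through steps 1–4 and 6–15).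

Steps most likely to fail:

1. Step 10. C-alkylation at the hindered, methyl-bearing para carbon may be outpaced by base-induced isomerization of the epoxide or by intermolecular O-alkylation. The fallback reverses the activation: instead of a nucleophilic phenolate, the epoxide is made electrophilic. It sets out from 13, which is silylated on phenol and acid (TBSCl, imidazole, DMF) to tert-butyldimethylsilyl (2R)-2-{3-bromo-2-[(tert-butyldimethylsilyl)oxy]-5-methyl-4-[2-((2R,3R)-3-methyloxiran-2-yl)ethyl]phenyl}propanoate F1. Treatment with BF3·OEt2 in CH2Cl2 at −78 °C should then trigger a cationic epoxide–arene cyclization in which the silyloxy-activated ring attacks C4 at the ipso-methyl para position with the same anti opening. Loss of the silyl group from the oxocarbenium ion and hydrolysis of the silyl ester on work-up return the route at 14.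

2. Step 14. Hydrogen may also saturate the C6=C7 bond or move it into conjugation with the ester (loss of C11), or be delivered to the wrong face of C10. The fallback gives up the differentiation of the two double bonds. It sets out from 17, which is hydrogenated exhaustively (H2, Pd/C, Et3N, longer time) to the saturated cis-fused keto ester methyl (2R)-2-[(4aR,7S,8R,8aS)-7-hydroxy-8,8a-dimethyl-3-oxodecahydronaphthalen-2-yl]propanoate F2 (ring carbon 2 as a mixture of epimers). Thermodynamic silylation (TMSOTf, Et3N, CH2Cl2) should give the more substituted enol ether methyl (2R)-2-[(4aR,7S,8R,8aS)-8,8a-dimethyl-3,7-bis(trimethylsilyloxy)-1,4,4a,5,6,7,8,8a-octahydronaphthalen-2-yl]propanoate F3. Saegusa–Ito oxidation (Pd(OAc)2, MeCN) then reintroduces the C6=C7 bond only, and mild acidic methanolysis of the remaining silyl ether returns the route at 18.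

3. Step 13. The hydride may add to the bromodienone (conjugate or 1,2-addition) or attack C3 with too little face selectivity. The fallback replaces the reagent by an enzyme: 16 is reduced with a ketoreductase chosen from a screening panel for the (S)-alcohol (NADPH recycled with isopropanol, pH 7 buffer with DMSO as cosolvent). This enzyme class reduces saturated ketones and leaves enones and esters alone. The reaction goes directly from 16 to 17, and no new compound arises.

Further compounds
F1 | step 10 | tert-butyldimethylsilyl (2R)-2-{3-bromo-2-[(tert-butyldimethylsilyl)oxy]-5-methyl-4-[2-((2R,3R)-3-methyloxiran-2-yl)ethyl]phenyl}propanoate | CC(C)(C)[Si](C)(C)Oc1c(Br)c(CC[C@H]2O[C@@H]2C)c(C)cc1[C@@H](C)C(=O)O[Si](C)(C)C(C)(C)C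
F2 | step 14 | methyl (2R)-2-[(4aR,7S,8R,8aS)-7-hydroxy-8,8a-dimethyl-3-oxodecahydronaphthalen-2-yl]propanoate (ring carbon 2 unassigned) | O[C@H]1CC[C@@H]2CC(=O)C([C@@H](C)C(=O)OC)C[C@]2(C)[C@H]1C
F3 | step 14 | methyl (2R)-2-[(4aR,7S,8R,8aS)-8,8a-dimethyl-3,7-bis(trimethylsilyloxy)-1,4,4a,5,6,7,8,8a-octahydronaphthalen-2-yl]propanoate | C[Si](C)(C)O[C@H]1CC[C@@H]2CC(O[Si](C)(C)C)=C([C@@H](C)C(=O)OC)C[C@]2(C)[C@H]1C
F0 | step 13 | none | none
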